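Retrosynthesis: the 4'-O-MOM, 7-O-Si(i-Pr)3 and C6-SiMe3 groups go first. Ring A is then cut at C4a–C5, C5–C6, C7–C8 and C8–C8a, which leaves a 6-aryl-4-pyron-2-yl diazomethyl ketone and the ynol ether Me3Si–C≡C–OSi(i-Pr)3.
Enabling feature: ring A bears oxygen at C5 and C7, meta to each other with C6–H between them, and shares the C4a=C8a double bond with ring C. That bond is the vinyl unit of a vinylketene, C5 its carbonyl carbon, and C6/C7 the two carbons of an oxygenated alkyne.
Further cuts: C8 (diazoalkane carbon), the O1 bridge of ring C (cyclodehydration), C4a–C8a and C3–C4 (two Claisen condensations), and the two aryl–prenyl bonds at C3' and C5' (cross-coupling).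
Forward order: ring B is dressed first, ring C is closed second, and ring A is grown last on the finished pyrone.
Stereochemistry: the target has no stereocentre and both alkenes end in CMe2. Only regiochemistry has to be set, and the polarity of the ynol ether sets it.

Key step: step 10

Remark: prenyl = 3-methylbut-2-en-1-yl. Flavone numbering (O1, C2, C3, C4, C4a, C5–C8, C8a, primed ring B) is also used for the atoms of the pyrone precursors, and compounds drawn as keto forms may be largely enolized.

Step 1
Reactants: 1 4-hydroxyacetophenone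
Product: 2 3',5'-dibromo-4'-hydroxyacetophenone
Conditions: Br2 (2.05 equiv), NaOAc, AcOH, 20 °C
Reagents that add atoms: bromine, BrBr
Why: Electrophilic aromatic bromination: the phenol directs both bromine atoms to its free ortho positions (para is held by the acetyl group), and the acetate buffer removes HBr so that acid-catalysed enolization and side-chain bromination stay slow.

Step 2
Reactants: 2 3',5'-dibromo-4'-hydroxyacetophenone
Product: 3 3',5'-dibromo-4'-(methoxymethoxy)acetophenone
Conditions: MOMCl, i-Pr2NEt, CH2Cl2, 0 → 20 °C
Reagents that add atoms: chloromethyl methyl ether, COCCl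
Why: O-Alkylation of the acidic 2,6-dibromophenol with the highly reactive chloromethyl ether (Williamson type) should give an acetal that resists the bases, the palladium step, the light and the heat ahead and leaves under dilute acid at the end.

Step 3
Reactants: 3 3',5'-dibromo-4'-(methoxymethoxy)acetophenone; 4 tributyl(3-methylbut-2-en-1-yl)stannane
Product: 5 4'-(methoxymethoxy)-3',5'-diprenylacetophenone
Conditions: 4 (2.4 equiv), Pd(PPh3)4 (5 mol %), DMF, 100 °C
Reagents that add atoms: none
Why: Twofold Stille coupling: zerovalent palladium inserts into each C–Br bond, the prenyl group is handed over from tin, and reductive elimination at the unsubstituted allyl terminus should give the linear prenyl arene, which sidesteps the O- versus C-alkylation and mono- versus dialkylation problems of direct phenoxide prenylation.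

Step 4
Reactants: 5 4'-(methoxymethoxy)-3',5'-diprenylacetophenone; 6 ethyl acetate
Product: 7 1-[4-(methoxymethoxy)-3,5-diprenylphenyl]butane-1,3-dione
Conditions: NaH, 6 (excess), THF, 0 → 65 °C; AcOH quench
Reagents that add atoms: none
Why: Crossed Claisen condensation of the methyl ketone enolate with ethyl acetate forms C3–C4 and is pulled forward by deprotonation of the 1,3-diketone, while acetal and alkenes are inert to base.

Step 5
Reactants: 7 1-[4-(methoxymethoxy)-3,5-diprenylphenyl]butane-1,3-dione; 8 diethyl oxalate
Product: 9 ethyl 6-[4-(methoxymethoxy)-3,5-diprenylphenyl]-2,4,6-trioxohexanoate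
Conditions: LiN(i-Pr)2 (2.1 equiv), THF, −78 → 0 °C; added to 8 (3 equiv), THF, −78 °C; AcOH quench, −78 °C
Reagents that add atoms: none
Why: Claisen condensation of a 1,3-diketone dianion: the second, far more basic carbanion sits on the terminal methyl group, so acylation by the oxalate forms C4a–C8a there and not at the central carbon, while inverse addition at −78 °C should suppress double addition and Dieckmann closure to a cyclopentanetrione.

Step 6
Reactants: 9 ethyl 6-[4-(methoxymethoxy)-3,5-diprenylphenyl]-2,4,6-trioxohexanoate
Product: 10 ethyl 6-[4-(methoxymethoxy)-3,5-diprenylphenyl]-4-oxo-4H-pyran-2-carboxylate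
Conditions: PPh3, CCl4, Et3N, THF, 20 → 50 °C
Reagents that add atoms: none
Why: Appel-type cyclodehydration of a 1,3,5-tricarbonyl compound to a 4-pyrone: one terminal enol oxygen becomes an oxyphosphonium leaving group and the enol oxygen at the other end displaces it by six-membered addition–elimination to close ring C (O1 bridge between C2 and C8a), in an amine-buffered medium that spares the acetal and the prenyl alkenes, which the customary strong-acid closure would not.

Step 7
Reactants: 10 ethyl 6-[4-(methoxymethoxy)-3,5-diprenylphenyl]-4-oxo-4H-pyran-2-carboxylate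
Product: 11 6-[4-(methoxymethoxy)-3,5-diprenylphenyl]-4-oxo-4H-pyran-2-carboxylic acid
Conditions: LiOH (1.05 equiv), THF–H2O, 0 °C; then 1 M HCl to pH 3, 0 °C
Reagents that add atoms: lithium hydroxide (the acid oxygen), [Li+].[OH-]
Why: Saponification: the ester sits on the electron-poor C8a next to O1 and is hydrolysed by one equivalent of hydroxide at 0 °C faster than hydroxide adds to the ring, as in the routine hydrolysis of chromone-2-carboxylates, and the brief cold acidification leaves the acetal intact.

Step 8
Reactants: 11 6-[4-(methoxymethoxy)-3,5-diprenylphenyl]-4-oxo-4H-pyran-2-carboxylic acid; 12 (trimethylsilyl)diazomethane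
Product: 14 2-diazo-1-{6-[4-(methoxymethoxy)-3,5-diprenylphenyl]-4-oxo-4H-pyran-2-yl}ethan-1-one, via mixed anhydride 13 (not isolated)
Conditions: i-BuOCOCl, N-methylmorpholine, THF, −15 °C; then 12 (2 equiv), MeCN, 0 → 20 °C, dark
Reagents that add atoms: isobutyl chloroformate, CC(C)COC(=O)Cl (its atoms stay only in 13)
Why: Arndt–Eistert-type acylation of a diazoalkane by a mixed carbonic anhydride brings in C8; the carbonate leaving group takes the silyl group from carbon and collapses to CO2, the medium stays neutral for the acetal, and low temperature with limited reagent should keep dipolar cycloaddition to the pyrone C=C bonds in check.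

Step 9
Reactants: 15 trimethylsilylacetylene
Product: 18 1-(triisopropylsilyloxy)-2-(trimethylsilyl)acetylene, via lithium acetylide 16 (not isolated), via lithium ynolate 17 (not isolated)
Conditions: n-BuLi, THF, −78 °C; t-BuOOLi (from t-BuOOH, LiN(SiMe3)2), THF, −78 → 0 °C; i-Pr3SiOTf, −78 → 0 °C
Reagents that add atoms: tert-butyl hydroperoxide (the oxygen atom), CC(C)(C)OO; triisopropylsilyl trifluoromethanesulfonate, CC(C)[Si](C(C)C)(C(C)C)OS(=O)(=O)C(F)(F)F; n-butyllithium (lithium of 16 and 17 only), [Li]CCCC
Why: Electrophilic oxygenation of a lithium acetylide with lithium tert-butyl peroxide gives the ynolate, and the bulky silyl triflate should silylate it at oxygen (the established route to triisopropylsilyloxyalkynes), all the more so as the carbon terminus already carries SiMe3.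

Step 10
Reactants: 14 2-diazo-1-{6-[4-(methoxymethoxy)-3,5-diprenylphenyl]-4-oxo-4H-pyran-2-yl}ethan-1-one; 18 1-(triisopropylsilyloxy)-2-(trimethylsilyl)acetylene
Product: 23 5-hydroxy-4'-(methoxymethoxy)-3',5'-diprenyl-7-(triisopropylsilyloxy)-6-(trimethylsilyl)flavone, via pyronylketene 19 (not isolated), via cyclobutenone 20 (not isolated), via dienylketene 21 (not isolated), via cyclohexadienone 22 (not isolated)
Conditions: 18 (2.5 equiv), degassed ClCH2CH2Cl, 440 nm LED, 20 °C; then PhMe, 110 °C
Reagents that add atoms: none
Why: Proposed new method: 440 nm light excites only the weak n–π* band of diazoketone 14, N2 leaves and the pyron-2-yl group migrates (Wolff rearrangement, new C8–C8a bond) to give ketene 19, which the ynol ether 18 traps by polar [2+2] addition (C5–C6 and C7–C8) as the four-membered ring of 20. On heating, 20 opens reversibly by four-electron conrotatory cleavage of C5–C8 to dienylketene 21, and since only the isomer with the pyronyl group cis to the ketene chain can react further, the whole equilibrium drains through it. Ring A closes by six-electron disrotatory electrocyclization of the C5=C6, C7=C8, C8a=C4a array, in which the electrophilic ketene carbon C5 bonds to C4a, the nucleophilic β-carbon of the O1–C8a=C4a enol ether, and the C4a–H of dienone 22, flanked by two carbonyl groups, then moves to oxygen to give the C5 phenol chelated to the C4 carbonyl. The closest known reaction type is the Danheiser benzannulation in its diazoketone form, established for vinyl, aryl and heteroaryl diazoketones with triisopropylsilyloxyalkynes, so the 4-pyrone as donor of the C=C bond and the silyl substituent on the alkyne are the untested points. The step needs regioselectivity, secured by the polarity of 18 (its silicon-bearing carbon is the nucleophile and the cation developing at the other carbon is stabilized by oxygen and by the β-silicon effect, so O ends at C7 and Si at C6) and by C8a having only one ring carbon neighbour, C4a, to close on, and it needs chemoselectivity over the two prenyl alkenes, secured by the far higher nucleophilicity of 18 and its use in excess. The stereocentres at C8 in 20 and at C4a in 22 are transient and vanish on aromatization, and the long wavelength leaves the arylpyrone and flavone chromophores unexcited, which shuts off the ultraviolet isomerization of 4-pyrones and light absorption by the product.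

Step 11
Reactants: 23 5-hydroxy-4'-(methoxymethoxy)-3',5'-diprenyl-7-(triisopropylsilyloxy)-6-(trimethylsilyl)flavone
Product: 24 5,7-dihydroxy-4'-(methoxymethoxy)-3',5'-diprenyl-6-(trimethylsilyl)flavone
Conditions: Bu4NF, AcOH (1 equiv each), THF, 0 °C
Reagents that add atoms: none
Why: Fluoride-induced Si–O cleavage: the C7 oxygen is a vinylogous carboxylate leaving group, so the silyl ether should fall at 0 °C, the acetic acid buffer keeps the medium non-basic, and any early loss of the C6 silyl group is harmless because step 12 removes it anyway.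

Step 12
Reactants: 24 5,7-dihydroxy-4'-(methoxymethoxy)-3',5'-diprenyl-6-(trimethylsilyl)flavone
Product: 25 honyucitrin (5,7,4'-trihydroxy-3',5'-diprenylflavone)
Conditions: HCl (0.5 M in MeOH), 40 °C
Reagents that add atoms: none
Why: Acid-catalysed acetal exchange with methanol frees the 4'-hydroxyl group and ipso-protonation at C6, which lies ortho to two hydroxyl groups and is β-stabilized by silicon, brings about protodesilylation, while dilute acid and mild warming should stay below the threshold for addition of the phenol to its ortho prenyl groups (chroman formation).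

Compound list
1 | 4-hydroxyacetophenone | CC(=O)c1ccc(O)cc1 | starting material
2 | 3',5'-dibromo-4'-hydroxyacetophenone | CC(=O)c1cc(Br)c(O)c(Br)c1 | intermediate
3 | 3',5'-dibromo-4'-(methoxymethoxy)acetophenone | CC(=O)c1cc(Br)c(OCOC)c(Br)c1 | intermediate
4 | tributyl(3-methylbut-2-en-1-yl)stannane | CCCC[Sn](CCCC)(CCCC)CC=C(C)C | starting material
5 | 4'-(methoxymethoxy)-3',5'-diprenylacetophenone | CC(=O)c1cc(CC=C(C)C)c(OCOC)c(CC=C(C)C)c1 | intermediate
6 | ethyl acetate | CCOC(C)=O | starting material
7 | 1-[4-(methoxymethoxy)-3,5-diprenylphenyl]butane-1,3-dione | CC(=O)CC(=O)c1cc(CC=C(C)C)c(OCOC)c(CC=C(C)C)c1 | intermediate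
8 | diethyl oxalate | CCOC(=O)C(=O)OCC | starting material
9 | ethyl 6-[4-(methoxymethoxy)-3,5-diprenylphenyl]-2,4,6-trioxohexanoate | CCOC(=O)C(=O)CC(=O)CC(=O)c1cc(CC=C(C)C)c(OCOC)c(CC=C(C)C)c1 | intermediate
10 | ethyl 6-[4-(methoxymethoxy)-3,5-diprenylphenyl]-4-oxo-4H-pyran-2-carboxylate | CCOC(=O)c1cc(=O)cc(-c2cc(CC=C(C)C)c(OCOC)c(CC=C(C)C)c2)o1 | intermediate
11 | 6-[4-(methoxymethoxy)-3,5-diprenylphenyl]-4-oxo-4H-pyran-2-carboxylic acid | OC(=O)c1cc(=O)cc(-c2cc(CC=C(C)C)c(OCOC)c(CC=C(C)C)c2)o1 | intermediate
12 | (trimethylsilyl)diazomethane | C[Si](C)(C)C=[N+]=[N-] | starting material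
13 | isobutyl carbonic anhydride of acid 11 | CC(C)COC(=O)OC(=O)c1cc(=O)cc(-c2cc(CC=C(C)C)c(OCOC)c(CC=C(C)C)c2)o1 | intermediate
14 | 2-diazo-1-{6-[4-(methoxymethoxy)-3,5-diprenylphenyl]-4-oxo-4H-pyran-2-yl}ethan-1-one | [N-]=[N+]=CC(=O)c1cc(=O)cc(-c2cc(CC=C(C)C)c(OCOC)c(CC=C(C)C)c2)o1 | intermediate
15 | trimethylsilylacetylene | C[Si](C)(C)C#C | starting material
16 | lithium (trimethylsilyl)acetylide | [Li+].[C-]#C[Si](C)(C)C | intermediate
17 | lithium 2-(trimethylsilyl)ethynolate | [Li+].[O-]C#C[Si](C)(C)C | intermediate
18 | 1-(triisopropylsilyloxy)-2-(trimethylsilyl)acetylene | C[Si](C)(C)C#CO[Si](C(C)C)(C(C)C)C(C)C | intermediate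
19 | 2-{6-[4-(methoxymethoxy)-3,5-diprenylphenyl]-4-oxo-4H-pyran-2-yl}ethenone | O=C=Cc1cc(=O)cc(-c2cc(CC=C(C)C)c(OCOC)c(CC=C(C)C)c2)o1 | intermediate
20 | 4-{6-[4-(methoxymethoxy)-3,5-diprenylphenyl]-4-oxo-4H-pyran-2-yl}-3-(triisopropylsilyloxy)-2-(trimethylsilyl)cyclobut-2-en-1-one (racemic) | O=C1C([Si](C)(C)C)=C(O[Si](C(C)C)(C(C)C)C(C)C)C1c1cc(=O)cc(-c2cc(CC=C(C)C)c(OCOC)c(CC=C(C)C)c2)o1 | intermediate
21 | 4-{6-[4-(methoxymethoxy)-3,5-diprenylphenyl]-4-oxo-4H-pyran-2-yl}-3-(triisopropylsilyloxy)-2-(trimethylsilyl)buta-1,3-dien-1-one, pyronyl group cis to the ketene-bearing carbon | O=C=C([Si](C)(C)C)/C(O[Si](C(C)C)(C(C)C)C(C)C)=C\c1cc(=O)cc(-c2cc(CC=C(C)C)c(OCOC)c(CC=C(C)C)c2)o1 | intermediate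
22 | 4a-H keto tautomer of 23 (4aH-chromene-4,5-dione, racemic) | O=C1C=C(c2cc(CC=C(C)C)c(OCOC)c(CC=C(C)C)c2)OC2=CC(O[Si](C(C)C)(C(C)C)C(C)C)=C([Si](C)(C)C)C(=O)C12 | intermediate
23 | 5-hydroxy-4'-(methoxymethoxy)-3',5'-diprenyl-7-(triisopropylsilyloxy)-6-(trimethylsilyl)flavone | COCOc1c(CC=C(C)C)cc(-c2cc(=O)c3c(O)c([Si](C)(C)C)c(O[Si](C(C)C)(C(C)C)C(C)C)cc3o2)cc1CC=C(C)C | intermediate
24 | 5,7-dihydroxy-4'-(methoxymethoxy)-3',5'-diprenyl-6-(trimethylsilyl)flavone | COCOc1c(CC=C(C)C)cc(-c2cc(=O)c3c(O)c([Si](C)(C)C)c(O)cc3o2)cc1CC=C(C)C | intermediate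
25 | honyucitrin | CC(C)=CCc1cc(-c2cc(=O)c3c(O)cc(O)cc3o2)cc(CC=C(C)C)c1O | target

Total step count: 12. Longest linear sequence: 11 steps (1–8 and 10–12); step 9 is a one-step branch.

Steps most likely to fail

1. Step 10.
What may go wrong: capture of the ketene by the crowded C-silylated ynol ether may be slower than ketene dimerization. The cascade may also stall at the cyclobutenone, because the silyl-stabilized dienylketene closes sluggishly onto the pyrone.
Fallback (known chemistry, ring A bought instead of built): the route sets out from acetophenone 5. Claisen condensation with diethyl carbonate (NaH, THF, reflux) should give the β-keto ester ethyl 3-[4-(methoxymethoxy)-3,5-diprenylphenyl]-3-oxopropanoate F1. Solvent-free thermal condensation of F1 with phloroglucinol (Mentzer flavone synthesis, microwave, about 240 °C, a few minutes) should give 5,7-dihydroxy-4'-(methoxymethoxy)-3',5'-diprenylflavone F2. This is a temperature range that aryl MOM ethers and aryl-bound prenyl groups tolerate in aromatic Claisen rearrangements. The conditions of step 12 then take F2 to the target, so the route is rejoined at 25.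

2. Step 9.
What may go wrong: peroxide or tert-butoxide may attack silicon and strip the C-silyl group. Oxygen transfer may remain incomplete, or the silyl group may migrate from oxygen to carbon during isolation.
Fallback: the route sets out from 12. Deprotonation with n-BuLi (THF, −78 °C) gives lithio(trimethylsilyl)diazomethane F3. Under CO (1 atm, −78 °C) F3 takes up carbon monoxide and loses nitrogen to form the same ynolate, with no peroxide or alkoxide in the flask. The route is rejoined at 17, which i-Pr3SiOTf converts to 18 as before.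

3. Step 6.
What may go wrong: the central C4 enol may be activated, or chloride may capture the oxyphosphonium intermediate, either of which could divert the closure. Insufficient buffering could cost the acetal.
Fallback (ring C closed before the acid-sensitive prenyl groups arrive): the route sets out from 3.
- The condensations of steps 4 and 5 should give 1-[3,5-dibromo-4-(methoxymethoxy)phenyl]butane-1,3-dione F4 and then ethyl 6-[3,5-dibromo-4-(methoxymethoxy)phenyl]-2,4,6-trioxohexanoate F5.
- With no alkene on board, the classical closure in hot ethanolic HCl can be used. It also removes the acetal and should give ethyl 6-(3,5-dibromo-4-hydroxyphenyl)-4-oxo-4H-pyran-2-carboxylate F6.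
- MOMCl and i-Pr2NEt restore the protecting group in ethyl 6-[3,5-dibromo-4-(methoxymethoxy)phenyl]-4-oxo-4H-pyran-2-carboxylate F7.
- Twofold Stille coupling of F7 with 4 under the conditions of step 3 rejoins the route at 10.

Further compounds
F1 | step 10 | ethyl 3-[4-(methoxymethoxy)-3,5-diprenylphenyl]-3-oxopropanoate | CCOC(=O)CC(=O)c1cc(CC=C(C)C)c(OCOC)c(CC=C(C)C)c1
F2 | step 10 | 5,7-dihydroxy-4'-(methoxymethoxy)-3',5'-diprenylflavone | COCOc1c(CC=C(C)C)cc(-c2cc(=O)c3c(O)cc(O)cc3o2)cc1CC=C(C)C
F3 | step 9 | lithio(trimethylsilyl)diazomethane | [Li]C(=[N+]=[N-])[Si](C)(C)C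
F4 | step 6 | 1-[3,5-dibromo-4-(methoxymethoxy)phenyl]butane-1,3-dione | CC(=O)CC(=O)c1cc(Br)c(OCOC)c(Br)c1
F5 | step 6 | ethyl 6-[3,5-dibromo-4-(methoxymethoxy)phenyl]-2,4,6-trioxohexanoate | CCOC(=O)C(=O)CC(=O)CC(=O)c1cc(Br)c(OCOC)c(Br)c1
F6 | step 6 | ethyl 6-(3,5-dibromo-4-hydroxyphenyl)-4-oxo-4H-pyran-2-carboxylate | CCOC(=O)c1cc(=O)cc(-c2cc(Br)c(O)c(Br)c2)o1
F7 | step 6 | ethyl 6-[3,5-dibromo-4-(methoxymethoxy)phenyl]-4-oxo-4H-pyran-2-carboxylate | CCOC(=O)c1cc(=O)cc(-c2cc(Br)c(OCOC)c(Br)c2)o1
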